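**Plan**

1. Retrosynthesis: the four silyl ethers come off last, then ring C is cut at C2–C3. C2 is benzylic to ring B and bound to O1, so it is traced to the OCH2 of a ring B benzyl ether on ring A. C3, alpha to the C4 carbonyl, is traced to the carbene carbon of an aryl diazomethyl ketone six atoms from that activated C–H bond.
2. Further cuts: the diazo group goes back to a methyl ketone (diazo transfer), the O1–CH2 bond to a Mitsunobu etherification, and the C6–geranyl bond to C-alkylation of 2,4,6-trihydroxyacetophenone with geranyl bromide.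
3. Forward: ring A is bought, geranylated, and its hydroxyls are differentiated in the order O7 (silyl), O1 (ring B benzyl), O5 (silyl). Ring B is bought as 3,4-dihydroxy-5-methoxybenzaldehyde and joined as its benzyl alcohol.
4. Ring C is the only ring made, by intramolecular rhodium carbenoid C–H insertion; buffered global desilylation ends the route.
5. Stereochemistry: the single stereocenter C2 (S) is set by the chiral dirhodium carboxylate, which picks one of two enantiotopic benzylic hydrogens of an achiral precursor. The E olefin is carried in with geranyl bromide.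

Key step: step 8

Assumption: flavanone numbering is used throughout (O1, C2, C3, C4, ring A C4a–C8a, ring B primed), ring A oxygens are named by their later flavanone positions, and "geranyl" means (2E)-3,7-dimethylocta-2,6-dien-1-yl.

Assumption: the sense of induction of Rh2(PTTL)4 (dirhodium tetrakis[N-phthaloyl-tert-leucinate]) on this substrate cannot be predicted with certainty. The route is written for the ligand enantiomer that gives 2S; a test shows which of the two this is.

**Route**

Step 1
Reactants: 1 2,4,6-trihydroxyacetophenone; 2 geranyl bromide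
Product: 3 1-(3-geranyl-2,4,6-trihydroxyphenyl)ethanone
Conditions: DBU, THF, 0 °C to rt
Reagents that add atoms: none
Why: Base-mediated C-alkylation (SN2) of the ambident phloroglucinol-type phenoxide by the allylic bromide should give one mono-C-geranyl isomer, because the two open ring positions of 1 are equivalent and the E olefin of 2 is not touched; O-alkylated and doubly alkylated material is removed by chromatography.

Step 2
Reactants: 3 1-(3-geranyl-2,4,6-trihydroxyphenyl)ethanone
Product: 4 1-[3-geranyl-2,6-dihydroxy-4-(triisopropylsilyloxy)phenyl]ethanone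
Conditions: i-Pr3SiCl (1.05 equiv), imidazole, DMF, −10 to 0 °C
Reagents that add atoms: triisopropylsilyl chloride, CC(C)[Si](Cl)(C(C)C)C(C)C
Why: Silyl ether formation should occur at the hydroxyl para to the acetyl group, which is the most acidic and the only one not hydrogen-bonded to the carbonyl, while the two chelated ortho hydroxyls react much more slowly with one equivalent of the bulky chloride.

Step 3
Reactants: 5 3,4-dihydroxy-5-methoxybenzaldehyde
Product: 6 3,4-bis(tert-butyldimethylsilyloxy)-5-methoxybenzaldehyde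
Conditions: t-BuMe2SiCl (2.4 equiv), imidazole, DMF, rt
Reagents that add atoms: tert-butyldimethylsilyl chloride, CC(C)(C)[Si](C)(C)Cl
Why: Standard imidazole-promoted silylation of both catechol hydroxyls gives a ring B unit whose protecting groups carry no C–H bond alpha to oxygen and leave with fluoride at the end.

Step 4
Reactants: 6 3,4-bis(tert-butyldimethylsilyloxy)-5-methoxybenzaldehyde
Product: 7 [3,4-bis(tert-butyldimethylsilyloxy)-5-methoxyphenyl]methanol
Conditions: NaBH4, THF/EtOH, 0 °C
Reagents that add atoms: none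
Why: Borohydride reduction of the aromatic aldehyde to the primary benzylic alcohol is fast at 0 °C and should leave the aryl silyl ethers intact during the short reaction time.

Step 5
Reactants: 4 1-[3-geranyl-2,6-dihydroxy-4-(triisopropylsilyloxy)phenyl]ethanone; 7 [3,4-bis(tert-butyldimethylsilyloxy)-5-methoxyphenyl]methanol
Product: 8 1-[6-{[3,4-bis(tert-butyldimethylsilyloxy)-5-methoxyphenyl]methoxy}-3-geranyl-2-hydroxy-4-(triisopropylsilyloxy)phenyl]ethanone
Conditions: PPh3, DIAD, THF, 0 °C to rt
Reagents that add atoms: none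
Why: Mitsunobu etherification of the acidic phenol with the primary benzylic alcohol runs under neutral conditions that spare the aryl silyl ethers, and should take place at the ortho hydroxyl flanked by C–H (the later O1) and not at the one crowded by the geranyl group, after which the remaining hydroxyl is deactivated by its hydrogen bond to the carbonyl.

Step 6
Reactants: 8 1-[6-{[3,4-bis(tert-butyldimethylsilyloxy)-5-methoxyphenyl]methoxy}-3-geranyl-2-hydroxy-4-(triisopropylsilyloxy)phenyl]ethanone
Product: 9 1-[6-{[3,4-bis(tert-butyldimethylsilyloxy)-5-methoxyphenyl]methoxy}-3-geranyl-2,4-bis(triisopropylsilyloxy)phenyl]ethanone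
Conditions: i-Pr3SiOTf, 2,6-lutidine, CH2Cl2, 0 °C to rt
Reagents that add atoms: triisopropylsilyl trifluoromethanesulfonate, CC(C)[Si](OS(=O)(=O)C(F)(F)F)(C(C)C)C(C)C
Why: The silyl triflate with a hindered pyridine base is reactive enough to silylate the hydrogen-bonded, doubly flanked phenol, while 2,6-lutidine is too weak a base to enolize the methyl ketone at a competitive rate.

Step 7
Reactants: 9 1-[6-{[3,4-bis(tert-butyldimethylsilyloxy)-5-methoxyphenyl]methoxy}-3-geranyl-2,4-bis(triisopropylsilyloxy)phenyl]ethanone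
Product: 11 2-diazo-1-[6-{[3,4-bis(tert-butyldimethylsilyloxy)-5-methoxyphenyl]methoxy}-3-geranyl-2,4-bis(triisopropylsilyloxy)phenyl]ethanone, via trifluoroacetyl ketone 10 (not isolated)
Conditions: LiN(SiMe3)2, THF, −78 °C; CF3CO2CH2CF3; cold dilute aq HCl wash; then MsN3, Et3N, H2O (1 equiv), MeCN, rt
Reagents that add atoms: methanesulfonyl azide, CS(=O)(=O)N=[N+]=[N-] (both diazo nitrogens); 2,2,2-trifluoroethyl trifluoroacetate, O=C(OCC(F)(F)F)C(F)(F)F (trifluoroacetyl group of 10 only, lost again on the way to 11)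
Why: In this detrifluoroacetylative (Regitz-type deacylating) diazo transfer the kinetic lithium enolate of the methyl ketone undergoes Claisen condensation with the trifluoroacetate to give the activated 1,3-diketone 10, which accepts the diazo group from the sulfonyl azide and loses the trifluoroacetyl group as the N-acylsulfonamide, so the terminal diazoketone forms without an acid chloride or diazomethane and without touching silyl ethers, benzyl ether or olefins.

Step 8
Reactants: 11 2-diazo-1-[6-{[3,4-bis(tert-butyldimethylsilyloxy)-5-methoxyphenyl]methoxy}-3-geranyl-2,4-bis(triisopropylsilyloxy)phenyl]ethanone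
Product: 12 (2S)-2-[3,4-bis(tert-butyldimethylsilyloxy)-5-methoxyphenyl]-6-geranyl-5,7-bis(triisopropylsilyloxy)chroman-4-one
Conditions: Rh2(PTTL)4 (2 mol %, whichever enantiomer gives the 2S ketone), CH2Cl2, 4 Å MS, −20 to 0 °C, slow addition of 11
Reagents that add atoms: none
Why: The chiral divalent rhodium carboxylate takes up the diazo carbon of 11 with loss of N2 to give an electrophilic rhodium carbenoid at the future C3, which inserts into one of the two enantiotopic benzylic C–H bonds of the ArO–CH2–Ar unit through a concerted, asynchronous three-centre transition state with hydride-transfer character, forming C2–C3 and releasing the catalyst. The closest known reaction type is the chiral dirhodium tetracarboxylate-catalysed intramolecular C–H insertion of ortho-alkoxyaryl diazoketones to chroman-4-ones. Ring C closes as a six-membered ring by 1,6-insertion (the carbenoid carbon bonds to the carbon six atoms away), the only insertion mode open because the 1,5 position is the ether oxygen and carries no hydrogen. The new stereocenter C2 is set by the catalyst alone: the substrate is achiral, and the chiral pocket of the four N-phthaloyl-tert-leucinate ligands decides which enantiotopic hydrogen is replaced. The step needs insertion to win over attack on the O1 lone pair (oxonium ylide, then [1,2]-benzyl Stevens shift to a benzofuran-3-one), over reaction at the other ortho oxygen and over cyclopropanation of the geranyl olefins. This is secured by the hydridic character of the C–H bond (alpha to O1 and on a ring B with a para silyloxy donor), by the low basicity of an aryl ether oxygen conjugated to the ortho acyl group, by the bulky silyl ether on O5 that has no C–H bond alpha to oxygen, by the meta relation of the geranyl group to the acyl carbon, and by slow addition at high dilution.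

Step 9
Reactants: 12 (2S)-2-[3,4-bis(tert-butyldimethylsilyloxy)-5-methoxyphenyl]-6-geranyl-5,7-bis(triisopropylsilyloxy)chroman-4-one
Product: 13 (2S)-2-(3,4-dihydroxy-5-methoxyphenyl)-6-geranyl-5,7-dihydroxychroman-4-one (CNP0110161.1)
Conditions: Bu4NF/AcOH (1:1, 6 equiv), THF, 0 °C to rt, argon
Reagents that add atoms: none
Why: Fluoride-driven Si–O cleavage should remove all four aryl silyl ethers in one operation, and the acetic acid buffer keeps the liberated O7 and O4' phenols protonated so that ring C is not opened by retro-oxa-Michael reaction or quinone methide formation, which would racemize C2; the olefins and the methyl ether are inert.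

**Compound list**

1 | 2,4,6-trihydroxyacetophenone | CC(=O)c1c(O)cc(O)cc1O | starting material
2 | geranyl bromide, (2E)-1-bromo-3,7-dimethylocta-2,6-diene | CC(C)=CCC/C(C)=C/CBr | starting material
3 | 1-(3-geranyl-2,4,6-trihydroxyphenyl)ethanone | CC(=O)c1c(O)cc(O)c(C/C=C(\C)CCC=C(C)C)c1O | intermediate
4 | 1-[3-geranyl-2,6-dihydroxy-4-(triisopropylsilyloxy)phenyl]ethanone | CC(=O)c1c(O)cc(O[Si](C(C)C)(C(C)C)C(C)C)c(C/C=C(\C)CCC=C(C)C)c1O | intermediate
5 | 3,4-dihydroxy-5-methoxybenzaldehyde | COc1cc(C=O)cc(O)c1O | starting material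
6 | 3,4-bis(tert-butyldimethylsilyloxy)-5-methoxybenzaldehyde | COc1cc(C=O)cc(O[Si](C)(C)C(C)(C)C)c1O[Si](C)(C)C(C)(C)C | intermediate
7 | [3,4-bis(tert-butyldimethylsilyloxy)-5-methoxyphenyl]methanol | COc1cc(CO)cc(O[Si](C)(C)C(C)(C)C)c1O[Si](C)(C)C(C)(C)C | intermediate
8 | 1-[6-{[3,4-bis(tert-butyldimethylsilyloxy)-5-methoxyphenyl]methoxy}-3-geranyl-2-hydroxy-4-(triisopropylsilyloxy)phenyl]ethanone | CC(=O)c1c(OCc2cc(OC)c(O[Si](C)(C)C(C)(C)C)c(O[Si](C)(C)C(C)(C)C)c2)cc(O[Si](C(C)C)(C(C)C)C(C)C)c(C/C=C(\C)CCC=C(C)C)c1O | intermediate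
9 | 1-[6-{[3,4-bis(tert-butyldimethylsilyloxy)-5-methoxyphenyl]methoxy}-3-geranyl-2,4-bis(triisopropylsilyloxy)phenyl]ethanone | CC(=O)c1c(OCc2cc(OC)c(O[Si](C)(C)C(C)(C)C)c(O[Si](C)(C)C(C)(C)C)c2)cc(O[Si](C(C)C)(C(C)C)C(C)C)c(C/C=C(\C)CCC=C(C)C)c1O[Si](C(C)C)(C(C)C)C(C)C | intermediate
10 | 1-[6-{[3,4-bis(tert-butyldimethylsilyloxy)-5-methoxyphenyl]methoxy}-3-geranyl-2,4-bis(triisopropylsilyloxy)phenyl]-4,4,4-trifluorobutane-1,3-dione | O=C(CC(=O)C(F)(F)F)c1c(OCc2cc(OC)c(O[Si](C)(C)C(C)(C)C)c(O[Si](C)(C)C(C)(C)C)c2)cc(O[Si](C(C)C)(C(C)C)C(C)C)c(C/C=C(\C)CCC=C(C)C)c1O[Si](C(C)C)(C(C)C)C(C)C | intermediate (not isolated)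
11 | 2-diazo-1-[6-{[3,4-bis(tert-butyldimethylsilyloxy)-5-methoxyphenyl]methoxy}-3-geranyl-2,4-bis(triisopropylsilyloxy)phenyl]ethanone | [N-]=[N+]=CC(=O)c1c(OCc2cc(OC)c(O[Si](C)(C)C(C)(C)C)c(O[Si](C)(C)C(C)(C)C)c2)cc(O[Si](C(C)C)(C(C)C)C(C)C)c(C/C=C(\C)CCC=C(C)C)c1O[Si](C(C)C)(C(C)C)C(C)C | intermediate
12 | (2S)-2-[3,4-bis(tert-butyldimethylsilyloxy)-5-methoxyphenyl]-6-geranyl-5,7-bis(triisopropylsilyloxy)chroman-4-one | COc1cc([C@@H]2CC(=O)c3c(cc(O[Si](C(C)C)(C(C)C)C(C)C)c(C/C=C(\C)CCC=C(C)C)c3O[Si](C(C)C)(C(C)C)C(C)C)O2)cc(O[Si](C)(C)C(C)(C)C)c1O[Si](C)(C)C(C)(C)C | intermediate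
13 | (2S)-2-(3,4-dihydroxy-5-methoxyphenyl)-6-geranyl-5,7-dihydroxychroman-4-one | COc1cc([C@@H]2CC(=O)c3c(cc(O)c(C/C=C(\C)CCC=C(C)C)c3O)O2)cc(O)c1O | target

**Step count and risks**

Total steps: 9. Longest linear sequence: 7 (steps 1, 2, 5, 6, 7, 8, 9 from compound 1); steps 3 and 4 form the two-step ring B branch that joins at step 5.

The three steps most likely to fail:

Step 8. The carbenoid may be captured by the lone pair of O1 and undergo a [1,2]-benzyl shift faster than it inserts, or the catalyst may discriminate the two enantiotopic benzylic hydrogens poorly. In step 8 one catalyst has to meet both demands, and the fallback separates them. It sets out from 11, which is cyclised with an achiral dirhodium tetracarboxylate chosen only for insertion over ylide formation (Rh2(OAc)4 or Rh2(O2CCPh3)4, CH2Cl2, slow addition) to give racemic 2-[3,4-bis(tert-butyldimethylsilyloxy)-5-methoxyphenyl]-6-geranyl-5,7-bis(triisopropylsilyloxy)chroman-4-one F1. This racemate is then resolved kinetically by asymmetric transfer hydrogenation (RuCl(p-cymene)[(R,R)-TsDPEN] or its mirror image, whichever a small-scale test shows to reduce the 2R ketone faster; HCO2H/Et3N, EtOAc, rt, stopped near half conversion). The 2R ketone is converted into the cis alcohol (2R,4R)-2-[3,4-bis(tert-butyldimethylsilyloxy)-5-methoxyphenyl]-6-geranyl-5,7-bis(triisopropylsilyloxy)chroman-4-ol F2, the isolated olefins are not reduced, and the unreacted 2S ketone is separated by chromatography. The fallback returns to the route at 12.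

Step 5. Etherification may occur at the geranyl-flanked hydroxyl or at both ortho hydroxyls, which would lead into the 8-geranyl series. The fallback makes the ether on a symmetric phenol and brings in the geranyl group afterwards. It sets out from 1 and 7. Compound 1 is silylated at its para hydroxyl (i-Pr3SiCl, imidazole, DMF, 0 °C) to 1-[2,6-dihydroxy-4-(triisopropylsilyloxy)phenyl]ethanone F3, whose two ortho hydroxyls are equivalent. Mitsunobu reaction with 7 (PPh3, DIAD, THF) gives 1-[2-{[3,4-bis(tert-butyldimethylsilyloxy)-5-methoxyphenyl]methoxy}-6-hydroxy-4-(triisopropylsilyloxy)phenyl]ethanone F4. Amine-catalysed ortho bromination of the remaining phenol (N-bromosuccinimide, catalytic i-Pr2NH, CH2Cl2, −78 to 0 °C) gives 1-[3-bromo-6-{[3,4-bis(tert-butyldimethylsilyloxy)-5-methoxyphenyl]methoxy}-2-hydroxy-4-(triisopropylsilyloxy)phenyl]ethanone F5. Stille coupling with tributyl(geranyl)stannane (Pd2(dba)3, P(t-Bu)3, toluene, 80 °C) then installs the geranyl group between the hydroxyl and the silyloxy group. The fallback returns to the route at 8.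

Step 6. The doubly flanked, hydrogen-bonded hydroxyl may resist the bulky triflate, or the methyl ketone may be silylated on its enol oxygen instead. The fallback changes the protecting-group plan for O5 to the smaller tert-butyldimethylsilyl ether, which also has no C–H bond alpha to oxygen. It sets out from 8, which is silylated with t-BuMe2SiOTf and 2,6-lutidine (CH2Cl2, 0 °C) to 1-[6-{[3,4-bis(tert-butyldimethylsilyloxy)-5-methoxyphenyl]methoxy}-2-(tert-butyldimethylsilyloxy)-3-geranyl-4-(triisopropylsilyloxy)phenyl]ethanone F6. Under the conditions of step 7 this passes through the trifluoroacetyl ketone 1-[6-{[3,4-bis(tert-butyldimethylsilyloxy)-5-methoxyphenyl]methoxy}-2-(tert-butyldimethylsilyloxy)-3-geranyl-4-(triisopropylsilyloxy)phenyl]-4,4,4-trifluorobutane-1,3-dione F7 to 2-diazo-1-[6-{[3,4-bis(tert-butyldimethylsilyloxy)-5-methoxyphenyl]methoxy}-2-(tert-butyldimethylsilyloxy)-3-geranyl-4-(triisopropylsilyloxy)phenyl]ethanone F8. The conditions of step 8 should convert this into (2S)-2-[3,4-bis(tert-butyldimethylsilyloxy)-5-methoxyphenyl]-5-(tert-butyldimethylsilyloxy)-6-geranyl-7-(triisopropylsilyloxy)chroman-4-one F9. The buffered fluoride of step 9 removes all four silyl groups, so the fallback returns to the route at 13.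

Further compounds
F1 | step 8 | racemic 2-[3,4-bis(tert-butyldimethylsilyloxy)-5-methoxyphenyl]-6-geranyl-5,7-bis(triisopropylsilyloxy)chroman-4-one | COc1cc(C2CC(=O)c3c(cc(O[Si](C(C)C)(C(C)C)C(C)C)c(C/C=C(\C)CCC=C(C)C)c3O[Si](C(C)C)(C(C)C)C(C)C)O2)cc(O[Si](C)(C)C(C)(C)C)c1O[Si](C)(C)C(C)(C)C
F2 | step 8 | (2R,4R)-2-[3,4-bis(tert-butyldimethylsilyloxy)-5-methoxyphenyl]-6-geranyl-5,7-bis(triisopropylsilyloxy)chroman-4-ol | COc1cc([C@H]2C[C@@H](O)c3c(cc(O[Si](C(C)C)(C(C)C)C(C)C)c(C/C=C(\C)CCC=C(C)C)c3O[Si](C(C)C)(C(C)C)C(C)C)O2)cc(O[Si](C)(C)C(C)(C)C)c1O[Si](C)(C)C(C)(C)C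
F3 | step 5 | 1-[2,6-dihydroxy-4-(triisopropylsilyloxy)phenyl]ethanone | CC(=O)c1c(O)cc(O[Si](C(C)C)(C(C)C)C(C)C)cc1O
F4 | step 5 | 1-[2-{[3,4-bis(tert-butyldimethylsilyloxy)-5-methoxyphenyl]methoxy}-6-hydroxy-4-(triisopropylsilyloxy)phenyl]ethanone | CC(=O)c1c(OCc2cc(OC)c(O[Si](C)(C)C(C)(C)C)c(O[Si](C)(C)C(C)(C)C)c2)cc(O[Si](C(C)C)(C(C)C)C(C)C)cc1O
F5 | step 5 | 1-[3-bromo-6-{[3,4-bis(tert-butyldimethylsilyloxy)-5-methoxyphenyl]methoxy}-2-hydroxy-4-(triisopropylsilyloxy)phenyl]ethanone | CC(=O)c1c(OCc2cc(OC)c(O[Si](C)(C)C(C)(C)C)c(O[Si](C)(C)C(C)(C)C)c2)cc(O[Si](C(C)C)(C(C)C)C(C)C)c(Br)c1O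
F6 | step 6 | 1-[6-{[3,4-bis(tert-butyldimethylsilyloxy)-5-methoxyphenyl]methoxy}-2-(tert-butyldimethylsilyloxy)-3-geranyl-4-(triisopropylsilyloxy)phenyl]ethanone | CC(=O)c1c(OCc2cc(OC)c(O[Si](C)(C)C(C)(C)C)c(O[Si](C)(C)C(C)(C)C)c2)cc(O[Si](C(C)C)(C(C)C)C(C)C)c(C/C=C(\C)CCC=C(C)C)c1O[Si](C)(C)C(C)(C)C
F7 | step 6 | 1-[6-{[3,4-bis(tert-butyldimethylsilyloxy)-5-methoxyphenyl]methoxy}-2-(tert-butyldimethylsilyloxy)-3-geranyl-4-(triisopropylsilyloxy)phenyl]-4,4,4-trifluorobutane-1,3-dione | O=C(CC(=O)C(F)(F)F)c1c(OCc2cc(OC)c(O[Si](C)(C)C(C)(C)C)c(O[Si](C)(C)C(C)(C)C)c2)cc(O[Si](C(C)C)(C(C)C)C(C)C)c(C/C=C(\C)CCC=C(C)C)c1O[Si](C)(C)C(C)(C)C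
F8 | step 6 | 2-diazo-1-[6-{[3,4-bis(tert-butyldimethylsilyloxy)-5-methoxyphenyl]methoxy}-2-(tert-butyldimethylsilyloxy)-3-geranyl-4-(triisopropylsilyloxy)phenyl]ethanone | [N-]=[N+]=CC(=O)c1c(OCc2cc(OC)c(O[Si](C)(C)C(C)(C)C)c(O[Si](C)(C)C(C)(C)C)c2)cc(O[Si](C(C)C)(C(C)C)C(C)C)c(C/C=C(\C)CCC=C(C)C)c1O[Si](C)(C)C(C)(C)C
F9 | step 6 | (2S)-2-[3,4-bis(tert-butyldimethylsilyloxy)-5-methoxyphenyl]-5-(tert-butyldimethylsilyloxy)-6-geranyl-7-(triisopropylsilyloxy)chroman-4-one | COc1cc([C@@H]2CC(=O)c3c(cc(O[Si](C(C)C)(C(C)C)C(C)C)c(C/C=C(\C)CCC=C(C)C)c3O[Si](C)(C)C(C)(C)C)O2)cc(O[Si](C)(C)C(C)(C)C)c1O[Si](C)(C)C(C)(C)C
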